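Remark on the chemistry (assumption): the (R,S,S) antipode of the binaphthol/bis(1-phenylethyl)amine phosphoramidite is taken to deliver the alkenyl group to the enone face that leads to 3S in 16, by analogy with the facial sense of this ligand family with dialkylzinc reagents; should the sense be opposite, the (S,R,R) antipode is used and nothing else changes.

## Structural features

The target 28 is a bisabolane-type sesquiterpenoid diester: a 1-methyl-7-oxabicyclo[4.1.0]heptan-2-one (a cyclohexanone with an oxirane fused at C1–C6, hence an α,β-epoxy ketone) with a senecioate on C3 and a 6-methylhepta-1,5-dien-2-yl chain on C4, whose C8 hydroxyl is esterified with angelic acid. Positions are numbered throughout as C1 (methyl-bearing oxirane carbon), C2 (ketone), C3, C4, C5 (CH2), C6 (oxirane CH) in the ring and C7 (=C14H2), C8, C9, C10=C11 in the chain; the configuration is 1S,3S,4S,6S in the ring and S at C8. The C3 oxygen and the C4 chain are trans, and the oxirane lies cis to the C4 chain and trans to the C3 oxygen. The four ring stereocentres are contiguous around the ketone, whereas C8 is held apart from C4 by the sp2 carbon C7, so no ring relays stereochemical information between ring and chain. Fragile elements are the epoxy ketone (nucleophiles, base, strong acid), the epimerisable C3 centre once it is α-acyloxy, the Z-configured angelate (it slips to the tiglate on activation), the electron-rich C10=C11 alkene (electrophilic oxidants, HBr) and the allylic C8 ester. The real difficulties are the C4/C8 relationship, an oxirane on the ring face that an axial nucleophilic epoxidation of a carvone-like enone would not choose, and two different unsaturated esters on two secondary hydroxyls. The key step exploits the fact that C3 and C4 are the α and β carbons of the C2 carbonyl and are trans: C2–C3–C4 maps onto cyclohex-2-en-1-one, which takes the C7 alkenyl nucleophile at C4 and an electrophilic oxygen at C3 in one operation.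

## Logic of the disconnections

28 is cut first at the C8–O acyl bond, giving 27 and the angeloyl donor. The angelate is the group most prone to geometric isomerisation and is therefore introduced last. The gain is that every earlier step works with robust silyl ethers; the demand is an esterification of a hindered allylic alcohol that does not scramble the Z alkene.

27 is traced through 26 and 25 to 24 by cutting the C8 O–Si exchange, the C3–O acyl bond and the C3 O–Si exchange. Keeping the two hydroxyls as a triethylsilyl and a tert-butyldimethylsilyl ether differentiates them for the two acids. The forward steps must cleave the triethylsilyl ether in the presence of the other, and later the tert-butyldimethylsilyl ether without opening the epoxy ketone.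

24 is cut at the two oxirane C–O bonds (C1–O, C6–O) back through 23 and 22 to 21, with the C2 carbonyl held for two steps as a hydroxyl. A direct nucleophilic epoxidation of 21 would be expected to place the oxirane trans to the C4 chain, so the oxygen is instead delivered from a C2 hydroxyl that sits on the required face. The demand is hydride addition to C2 giving the 1,2-trans alcohol 22, and an epoxidation that touches only the allylic C1=C6 alkene.

21 is cut at the C1–CH3 bond to 20 and further at C1–I to 19. Introducing the methyl by cross-coupling on the enone avoids a second, regiochemically ambiguous enolisation of a 2-methyl-6-silyloxycyclohexanone. The price is one extra step; the demand is a clean methyl transfer to an α-iodoenone.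

19 is cut at the C1=C6 unsaturation to 17 by way of 18. This requires kinetic enolisation at the C1 methylene and not at C3, which the silyloxy group and the C4 branch disfavour. 17 goes back to 16 by the O–Si bond.

16 is cut at C4–C7 and at C3–O to 10 and 11. This is the convergent step: the ring comes from a commodity enone, the whole chain with C8 and the methylene comes from 10, and both ring stereocentres of this stage are set. The forward step needs ligand control at C4 that is independent of C8, alkenyl rather than methyl transfer, and oxidation of a regiodefined enolate anti to the new substituent. The design is tightened in two ways: 12 is transmetalated cold so that silyl migration or allene formation gets no time, and the aluminium enolate is turned into an aluminate before the oxidant is added.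

10 is cut at C7–Br (with C14–H) to 8 by way of 9, a Markovnikov hydrobromination of a terminal alkyne that must tolerate the silyl ether and the trisubstituted alkene. 8 is simplified through 7 to 6 by the C–Si and O–Si bonds.

6 is cut at the C8–H bond to 5, so the only chain stereocentre comes from an enantioselective ketone reduction. The reduction must distinguish alkynyl from alkyl and must not move the β,γ-alkene into conjugation.

5 is cut at C7–C8 to 2 and 3 (through 4), an acetylide acylation that must stop at the ketone. 2 is cut at the amide C–N bond to 1.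

## Other disconnections considered

Alternative 1: The C8–O bond and the C7=C14 methylene are traced back to an oxirane across C7–C8 in which C14 is a hydroxymethyl group, the epoxy alcohol A1. A1 would arise from the Z allylic alcohol A2 by epoxidation with Ti(OiPr)4, a dialkyl tartrate and t-BuOOH; iodination of the primary hydroxyl and zinc-induced reductive opening would then release the C8 hydroxyl and the methylene.
- In favour: C8 is set by a reagent with a reliable facial rule. The hydroxyl-bound titanium peroxide would ignore C10=C11 and the enone. No alkenylmetal carrying a β-silyloxy group is needed, and the sensitive methylene appears late.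
- Against: A2 is a Z allylic alcohol with an α-branched substituent on C7, the slowest and least selective substrate class for this epoxidation, and the neighbouring C4 centre invites a mismatched pairing. The step forms no carbon–carbon bond, so the ring with C3 and C4 and the stereodefined trisubstituted alkene of A2 must all be secured separately, and two more operations are needed to transpose the oxygen.
- Comparison on structure: the step leaves one lasting stereocentre and no skeletal bond, against two stereocentres and two bonds for the chosen step.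
- Comparison on mechanism: both rely on a chiral catalyst overriding resident stereocentres. For C8 alone the tartrate method is in principle the equal of the transfer hydrogenation of 5, and in chemoselectivity toward the chain alkenes it is equal or better, but it is asked to work on a poorer substrate class.
- Comparison on step economy: the end game after A1 (ring epoxide, two esters) is no shorter than in the chosen plan and the route to A2 is longer, so the total should be higher.

Alternative 2: The C1–C2 bond and the bond from C2 to the future methyl carbon are cut, leading to the bicyclo[4.1.0]heptan-1-ol A3. A3 would come from the open-chain ω-alkenyl ester A4 by an intramolecular Kulinkovich reaction (Ti(OiPr)4 or ClTi(OiPr)3 with c-C6H11MgCl): the titanacyclopropane, a divalent-titanium alkene complex, exchanges onto the terminal alkene and adds twice to the ester, closing the six-membered ring and the cyclopropane together.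
- In favour: carbocycle and methyl carbon are installed in one step at the right position. Ligand exchange prefers the monosubstituted alkene over C7=C14 and C10=C11. The new centres of A3 (C1, C2) are erased later, so their configuration need not be controlled. The step replaces the iodination and methyl coupling of the chosen plan, and on that count it is the better.
- Against: A4 is an acyclic chain in which the vicinal C3/C4 pair and C8 must be set by open-chain stereocontrol. The α-alkoxy ester meets an excess of Grignard reagent. Unmasking needs selective cleavage of the outer cyclopropane bond and not the ring-fusion bond, followed by a dehydrogenation that faces the same C1-versus-C3 question as the chosen plan, and a benzyl-type ether has to be removed late.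
- Comparison on structure: one ring and two C–C bonds but no lasting stereocentre, against no ring, one C–C and one C–O bond and two stereocentres.
- Comparison on mechanism: a stoichiometric low-valent titanium process with little stereochemical burden, against a catalytic asymmetric addition carrying the main stereochemical burden.
- Comparison on step economy: similar after the key step, clearly longer before it.

Alternative 3: The C4–C5 bond is cut, leading to the cyclohexenol A5, which is the same compound as 22 of the chosen route. A5 would come from the acyclic epoxy allylsilane A6: a Lewis acid such as BF3·OEt2 or Me2AlCl opens the C1–C2 vinyl oxirane to an allyl cation, C4 of the allylsilane attacks C5, and loss of silicon leaves the C7=C14 methylene.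
- In favour: A5 is reached in one ring-forming step with the C1 methyl, the C1=C6 alkene, the C2 hydroxyl and the methylene in place, where the chosen plan needs steps 7 to 12. The C2 configuration is carried stereospecifically from the oxirane and does not depend on a diastereoselective hydride addition; on this point the alternative is the better.
- Against: A6 needs C2, C3, C8 and the allylsilane geometry defined in a polyfunctional open chain. C4 would be set by substrate control alone through a chair-like transition state whose preference relative to the C3 silyloxy group is uncertain. The cation can also be lost to capture at C1, hydride shift to a ketone, elimination, or attack by C10=C11, and two silyl ethers must survive the Lewis acid.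
- Comparison on structure: one ring, one C–C bond and one new stereocentre (C4), against two bonds and two stereocentres without ring closure.
- Comparison on mechanism: a cationic cyclisation under substrate control, against a catalyst-controlled conjugate addition.
- Comparison on step economy: the route after A5 equals steps 13 to 18 of the chosen plan, but assembling A6 should cost considerably more steps than steps 1 to 12.

Key step: step 7

## Route

Step 1
Reactants: 1 4-methylpent-3-enoic acid
Product: 2 N-methoxy-N,4-dimethylpent-3-enamide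
Conditions: CDI, CH2Cl2, 0 °C → rt; then MeNHOMe·HCl, rt
Reagents that add atoms: N,O-dimethylhydroxylamine hydrochloride, CNOC.Cl
Why: Weinreb amide formation through the acyl imidazolide; the near-neutral medium should leave the β,γ-alkene out of conjugation.

Step 2
Reactants: 2 N-methoxy-N,4-dimethylpent-3-enamide; 3 ethynyltrimethylsilane
Product: 5 6-methyl-1-(trimethylsilyl)hept-5-en-1-yn-3-one, via lithium (trimethylsilyl)acetylide 4 (not isolated)
Conditions: 3, n-BuLi, THF, −78 °C; then 2, −78 → −20 °C; cold aq. NH4Cl
Reagents that add atoms: none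
Why: Acylation of a lithium acetylide by a Weinreb amide; the chelated tetrahedral adduct prevents over-addition and releases the ynone only on the mildly acidic quench, which should keep the doubly activated C9 methylene from isomerising.

Step 3
Reactants: 5 6-methyl-1-(trimethylsilyl)hept-5-en-1-yn-3-one
Product: 6 (3S)-6-methyl-1-(trimethylsilyl)hept-5-en-1-yn-3-ol
Conditions: Ru[(S,S)-TsDPEN](p-cymene) (1 mol %), i-PrOH, rt
Reagents that add atoms: none
Why: Noyori asymmetric transfer hydrogenation of an α,β-acetylenic ketone; the alkynyl group takes the place of the π-substituent in the six-membered hydride/proton transfer, so the (S,S) catalyst should give the S carbinol (C8), and the base-free medium should not shift the β,γ-alkene.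

Step 4
Reactants: 6 (3S)-6-methyl-1-(trimethylsilyl)hept-5-en-1-yn-3-ol
Product: 7 (3S)-3-(tert-butyldimethylsilyloxy)-6-methyl-1-(trimethylsilyl)hept-5-en-1-yne
Conditions: TBSCl, imidazole, DMF, rt
Reagents that add atoms: tert-butyldimethylsilyl chloride, CC(C)(C)[Si](C)(C)Cl
Why: Standard O-silylation of a secondary propargylic alcohol; the stereocentre is not touched.

Step 5
Reactants: 7 (3S)-3-(tert-butyldimethylsilyloxy)-6-methyl-1-(trimethylsilyl)hept-5-en-1-yne
Product: 8 (3S)-3-(tert-butyldimethylsilyloxy)-6-methylhept-5-en-1-yne
Conditions: K2CO3 (cat.), MeOH, rt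
Reagents that add atoms: none
Why: Methanolysis of the C(sp)–Si bond; the silyl ether on oxygen is stable to carbonate in methanol.

Step 6
Reactants: 8 (3S)-3-(tert-butyldimethylsilyloxy)-6-methylhept-5-en-1-yne
Product: 10 (3S)-2-bromo-3-(tert-butyldimethylsilyloxy)-6-methylhepta-1,5-diene, via alkenylborane 9 (not isolated)
Conditions: B-bromo-9-BBN (1.1 equiv), CH2Cl2, 0 °C; then AcOH, 0 °C; aq. NaHCO3
Reagents that add atoms: B-bromo-9-borabicyclo[3.3.1]nonane, BrB1C2CCCC1CCC2
Why: Bromoboration of a terminal alkyne (syn addition, bromine to the internal carbon, boron to the terminus) followed by protodeboronation with retention gives the 2-bromo-1-alkene; the reagent does not add to alkenes, and a small excess with prompt basic work-up should limit ether cleavage and HBr addition to C10=C11.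

Step 7
Reactants: 10 (3S)-2-bromo-3-(tert-butyldimethylsilyloxy)-6-methylhepta-1,5-diene; 11 cyclohex-2-en-1-one
Product: 16 (2S,3S)-3-[(3S)-3-(tert-butyldimethylsilyloxy)-6-methylhepta-1,5-dien-2-yl]-2-hydroxycyclohexan-1-one, via alkenyllithium 12 (not isolated), via alkenyldimethylalane 13 (not isolated), via dimethylaluminium enolate 14 (not isolated), via lithium aluminate enolate 15 (not isolated)
Conditions: t-BuLi (2 equiv), Et2O, −78 °C; Me2AlCl, −78 → −30 °C; 11, Cu(OTf)2 (5 mol %), (R,S,S)-binaphthol bis(1-phenylethyl)amine phosphoramidite (10 mol %), Et2O/THF, −30 °C; MeLi, −78 °C; 2-(phenylsulfonyl)-3-phenyloxaziridine, THF, −78 → −20 °C; aq. potassium sodium tartrate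
Reagents that add atoms: 2-(phenylsulfonyl)-3-phenyloxaziridine, O=S(=O)(c1ccccc1)N1OC1c1ccccc1
Why: Bromine–lithium exchange at −78 °C gives 12, which is intercepted at once by Me2AlCl so that the silyl group has no time to migrate from oxygen to C7; the alane 13 reduces Cu(OTf)2 to monovalent copper and hands over its sp2 group in preference to methyl, and the ligated alkenylcopper adds to the enone through a π-complex and a trivalent-copper intermediate, reductive elimination forming C4–C7 and leaving the aluminium enolate 14 with its double bond fixed between C2 and C3. The closest known reaction type is the copper/phosphoramidite-catalysed asymmetric conjugate addition of alkenylalanes to cyclic enones with electrophilic trapping of the aluminium enolate, joined here to the sulfonyloxaziridine hydroxylation of a metal enolate. No ring is closed. C4 is set by the ligand, which differentiates the two enone faces; the C8 centre sits on the nucleophile and is expected to modulate this control without overriding it. MeLi turns 14 into the more nucleophilic aluminate 15, whose C3 attacks the oxaziridine oxygen, the N–O bond breaks and the hemiaminal collapses to the sulfonimine and the C3 alkoxide. C3 is set by the substrate: the oxidant approaches the enolate face anti to the new branched C4 substituent, giving the trans 2S,3S arrangement. The step needs 1,4- over 1,2-addition (copper catalysis), alkenyl over methyl transfer (inherent in the mixed alane), a regiodefined enolate (formed only toward C3 and not equilibrated in the cold) and oxidation of the enolate in preference to the C7=C14 and C10=C11 alkenes (the oxaziridine does not epoxidise unactivated alkenes at these temperatures).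

Step 8
Reactants: 16 (2S,3S)-3-[(3S)-3-(tert-butyldimethylsilyloxy)-6-methylhepta-1,5-dien-2-yl]-2-hydroxycyclohexan-1-one
Product: 17 (2S,3S)-3-[(3S)-3-(tert-butyldimethylsilyloxy)-6-methylhepta-1,5-dien-2-yl]-2-(triethylsilyloxy)cyclohexan-1-one
Conditions: TESCl, imidazole, DMF, 0 °C
Reagents that add atoms: chlorotriethylsilane, CC[Si](Cl)(CC)CC
Why: O-silylation of the α-ketol under mild amine buffering, which should not epimerise C3; the triethylsilyl ether is later removable beside the tert-butyldimethylsilyl ether.

Step 9
Reactants: 17 (2S,3S)-3-[(3S)-3-(tert-butyldimethylsilyloxy)-6-methylhepta-1,5-dien-2-yl]-2-(triethylsilyloxy)cyclohexan-1-one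
Product: 19 (5S,6S)-5-[(3S)-3-(tert-butyldimethylsilyloxy)-6-methylhepta-1,5-dien-2-yl]-6-(triethylsilyloxy)cyclohex-2-en-1-one, via silyl enol ether 18 (not isolated)
Conditions: LiN(i-Pr)2, TMSCl, THF, −78 °C; solvent exchange; Pd(OAc)2 (1.1 equiv), MeCN, rt
Reagents that add atoms: none
Why: Saegusa–Ito dehydrogenation; kinetic deprotonation with internal silyl quench occurs at the open C1 methylene and not at the C3 hydrogen flanked by the silyloxy group and C4, and palladation of the enol silane by divalent palladium followed by β-hydride elimination from C6 gives the C1=C6 enone while the isolated alkenes should be left alone.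

Step 10
Reactants: 19 (5S,6S)-5-[(3S)-3-(tert-butyldimethylsilyloxy)-6-methylhepta-1,5-dien-2-yl]-6-(triethylsilyloxy)cyclohex-2-en-1-one
Product: 20 (5S,6S)-5-[(3S)-3-(tert-butyldimethylsilyloxy)-6-methylhepta-1,5-dien-2-yl]-2-iodo-6-(triethylsilyloxy)cyclohex-2-en-1-one
Conditions: I2, pyridine/CH2Cl2, 0 °C → rt
Reagents that add atoms: iodine, II
Why: α-Iodination of a cyclic enone by conjugate addition of pyridine, iodination of the enolate and elimination (Baylis–Hillman-type activation); only C1 is activated in this way, and iodine should add at most reversibly to C10=C11 in the absence of a nucleophile.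

Step 11
Reactants: 20 (5S,6S)-5-[(3S)-3-(tert-butyldimethylsilyloxy)-6-methylhepta-1,5-dien-2-yl]-2-iodo-6-(triethylsilyloxy)cyclohex-2-en-1-one
Product: 21 (5S,6S)-5-[(3S)-3-(tert-butyldimethylsilyloxy)-6-methylhepta-1,5-dien-2-yl]-2-methyl-6-(triethylsilyloxy)cyclohex-2-en-1-one
Conditions: MeB(OH)2, Pd(OAc)2 (5 mol %), SPhos (10 mol %), K3PO4, toluene/H2O, 60 °C
Reagents that add atoms: methylboronic acid, CB(O)O
Why: Suzuki–Miyaura coupling; α-iodoenones add readily to zerovalent palladium and the electron-rich biarylphosphine supports transfer and reductive elimination of the methyl group, while the trans C3/C4 arrangement is the thermodynamically preferred one so the mild base should not alter C3.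

Step 12
Reactants: 21 (5S,6S)-5-[(3S)-3-(tert-butyldimethylsilyloxy)-6-methylhepta-1,5-dien-2-yl]-2-methyl-6-(triethylsilyloxy)cyclohex-2-en-1-one
Product: 22 (1S,5S,6S)-5-[(3S)-3-(tert-butyldimethylsilyloxy)-6-methylhepta-1,5-dien-2-yl]-2-methyl-6-(triethylsilyloxy)cyclohex-2-en-1-ol
Conditions: NaBH4, CeCl3·7H2O, MeOH, −78 °C
Reagents that add atoms: none
Why: Luche 1,2-reduction; axial hydride addition to the half-chair with the C3 silyloxy group and the C4 chain pseudoequatorial should place the new C2 hydroxyl pseudoequatorial, trans to the C3 oxygen and cis to the C4 chain, as in carveol-type and 6-alkoxycyclohexenone reductions, and the cerium salt suppresses conjugate reduction.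

Step 13
Reactants: 22 (1S,5S,6S)-5-[(3S)-3-(tert-butyldimethylsilyloxy)-6-methylhepta-1,5-dien-2-yl]-2-methyl-6-(triethylsilyloxy)cyclohex-2-en-1-ol
Product: 23 (1R,2R,3S,4S,6S)-4-[(3S)-3-(tert-butyldimethylsilyloxy)-6-methylhepta-1,5-dien-2-yl]-1-methyl-3-(triethylsilyloxy)-7-oxabicyclo[4.1.0]heptan-2-ol
Conditions: VO(acac)2 (5 mol %), t-BuOOH, CH2Cl2, 0 °C → rt
Reagents that add atoms: tert-butyl hydroperoxide, CC(C)(C)OO
Why: Hydroxyl-directed epoxidation of an allylic alcohol by a vanadium-bound alkyl peroxide; oxygen is delivered to the C1=C6 face syn to the C2 hydroxyl, which sets C1 and C6 cis to the C4 chain and trans to the C3 oxygen, and the metal-bound oxidant should pass over the C7=C14 and C10=C11 alkenes as it does in cis-carveol.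

Step 14
Reactants: 23 (1R,2R,3S,4S,6S)-4-[(3S)-3-(tert-butyldimethylsilyloxy)-6-methylhepta-1,5-dien-2-yl]-1-methyl-3-(triethylsilyloxy)-7-oxabicyclo[4.1.0]heptan-2-ol
Product: 24 (1S,3S,4S,6S)-4-[(3S)-3-(tert-butyldimethylsilyloxy)-6-methylhepta-1,5-dien-2-yl]-1-methyl-3-(triethylsilyloxy)-7-oxabicyclo[4.1.0]heptan-2-one
Conditions: Dess–Martin periodinane, NaHCO3, CH2Cl2, 0 °C → rt
Reagents that add atoms: none
Why: Dess–Martin oxidation of a hindered secondary epoxy alcohol under buffered, non-basic conditions that should spare the oxirane, the silyl ethers and the alkenes.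

Step 15
Reactants: 24 (1S,3S,4S,6S)-4-[(3S)-3-(tert-butyldimethylsilyloxy)-6-methylhepta-1,5-dien-2-yl]-1-methyl-3-(triethylsilyloxy)-7-oxabicyclo[4.1.0]heptan-2-one
Product: 25 (1S,3S,4S,6S)-4-[(3S)-3-(tert-butyldimethylsilyloxy)-6-methylhepta-1,5-dien-2-yl]-3-hydroxy-1-methyl-7-oxabicyclo[4.1.0]heptan-2-one
Conditions: HF·pyridine, pyridine, THF, 0 °C
Reagents that add atoms: none
Why: Buffered fluoride cleavage differentiates the labile triethylsilyl ether next to the ketone from the hindered tert-butyldimethylsilyl ether at C8; the carbonyl-deactivated oxirane should tolerate the buffered reagent.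

Step 16
Reactants: 25 (1S,3S,4S,6S)-4-[(3S)-3-(tert-butyldimethylsilyloxy)-6-methylhepta-1,5-dien-2-yl]-3-hydroxy-1-methyl-7-oxabicyclo[4.1.0]heptan-2-one
Product: 26 (1S,3S,4S,6S)-4-[(3S)-3-(tert-butyldimethylsilyloxy)-6-methylhepta-1,5-dien-2-yl]-1-methyl-2-oxo-7-oxabicyclo[4.1.0]heptan-3-yl 3-methylbut-2-enoate
Conditions: 3-methylbut-2-enoyl chloride, pyridine, DMAP (cat.), CH2Cl2, 0 °C
Reagents that add atoms: 3-methylbut-2-enoyl chloride, CC(C)=CC(=O)Cl
Why: O-acylation of the α-ketol with an acid chloride; the weak base pyridine should limit vinylketene formation (deconjugation of the senecioyl unit) and C3 epimerisation.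

Step 17
Reactants: 26 (1S,3S,4S,6S)-4-[(3S)-3-(tert-butyldimethylsilyloxy)-6-methylhepta-1,5-dien-2-yl]-1-methyl-2-oxo-7-oxabicyclo[4.1.0]heptan-3-yl 3-methylbut-2-enoate
Product: 27 (1S,3S,4S,6S)-4-[(3S)-3-hydroxy-6-methylhepta-1,5-dien-2-yl]-1-methyl-2-oxo-7-oxabicyclo[4.1.0]heptan-3-yl 3-methylbut-2-enoate
Conditions: HF·pyridine, THF, 0 °C → rt
Reagents that add atoms: none
Why: Fluoride-mediated cleavage of the secondary silyl ether under weakly acidic, non-basic conditions, chosen so that the ester and the base-sensitive α-acyloxy epoxy ketone are not exposed to alkoxide or naked fluoride.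

Step 18
Reactants: 27 (1S,3S,4S,6S)-4-[(3S)-3-hydroxy-6-methylhepta-1,5-dien-2-yl]-1-methyl-2-oxo-7-oxabicyclo[4.1.0]heptan-3-yl 3-methylbut-2-enoate
Product: 28 (1S,3S,4S,6S)-1-methyl-4-[(3S)-6-methyl-3-{[(2Z)-2-methylbut-2-enoyl]oxy}hepta-1,5-dien-2-yl]-2-oxo-7-oxabicyclo[4.1.0]heptan-3-yl 3-methylbut-2-enoate
Conditions: (Z)-2-methylbut-2-enoic acid, 2,4,6-trichlorobenzoyl chloride, Et3N, toluene, rt; then 27, 75 °C (no DMAP)
Reagents that add atoms: (2Z)-2-methylbut-2-enoic acid (angelic acid), C/C=C(/C)C(=O)O
Why: Yamaguchi-type mixed-anhydride esterification run without a nucleophilic catalyst, the conditions under which angeloyl transfer is expected to keep the Z geometry because no reversible conjugate addition to the activated acyl unit can occur; C8 is not touched.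

## Compound list

1 | 4-methylpent-3-enoic acid | CC(C)=CCC(=O)O | starting material
2 | N-methoxy-N,4-dimethylpent-3-enamide | CC(C)=CCC(=O)N(C)OC | intermediate
3 | ethynyltrimethylsilane | C#C[Si](C)(C)C | starting material
4 | lithium (trimethylsilyl)acetylide (formed in the flask) | [Li]C#C[Si](C)(C)C | intermediate
5 | 6-methyl-1-(trimethylsilyl)hept-5-en-1-yn-3-one | CC(C)=CCC(=O)C#C[Si](C)(C)C | intermediate
6 | (3S)-6-methyl-1-(trimethylsilyl)hept-5-en-1-yn-3-ol | C[Si](C)(C)C#C[C@H](CC=C(C)C)O | intermediate
7 | (3S)-3-(tert-butyldimethylsilyloxy)-6-methyl-1-(trimethylsilyl)hept-5-en-1-yne | C[Si](C)(C)C#C[C@H](CC=C(C)C)O[Si](C)(C)C(C)(C)C | intermediate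
8 | (3S)-3-(tert-butyldimethylsilyloxy)-6-methylhept-5-en-1-yne | C#C[C@H](CC=C(C)C)O[Si](C)(C)C(C)(C)C | intermediate
9 | 9-[(1Z,3S)-2-bromo-3-(tert-butyldimethylsilyloxy)-6-methylhepta-1,5-dien-1-yl]-9-borabicyclo[3.3.1]nonane (formed in the flask) | Br/C(=C\B1C2CCCC1CCC2)[C@H](CC=C(C)C)O[Si](C)(C)C(C)(C)C | intermediate
10 | (3S)-2-bromo-3-(tert-butyldimethylsilyloxy)-6-methylhepta-1,5-diene | C=C(Br)[C@H](CC=C(C)C)O[Si](C)(C)C(C)(C)C | intermediate
11 | cyclohex-2-en-1-one | O=C1C=CCCC1 | starting material
12 | [(3S)-3-(tert-butyldimethylsilyloxy)-6-methylhepta-1,5-dien-2-yl]lithium (formed in the flask) | [Li]C(=C)[C@H](CC=C(C)C)O[Si](C)(C)C(C)(C)C | intermediate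
13 | [(3S)-3-(tert-butyldimethylsilyloxy)-6-methylhepta-1,5-dien-2-yl]dimethylalumane (formed in the flask) | C[Al](C)C(=C)[C@H](CC=C(C)C)O[Si](C)(C)C(C)(C)C | intermediate
14 | dimethylaluminium (3R)-3-[(3S)-3-(tert-butyldimethylsilyloxy)-6-methylhepta-1,5-dien-2-yl]cyclohex-1-en-1-olate (formed in the flask) | C=C([C@H](CC=C(C)C)O[Si](C)(C)C(C)(C)C)[C@@H]1CCCC(O[Al](C)C)=C1 | intermediate
15 | lithium trimethyl{[(3R)-3-[(3S)-3-(tert-butyldimethylsilyloxy)-6-methylhepta-1,5-dien-2-yl]cyclohex-1-en-1-yl]oxy}aluminate (formed in the flask) | [Li+].C=C([C@H](CC=C(C)C)O[Si](C)(C)C(C)(C)C)[C@@H]1CCCC(O[Al-](C)(C)C)=C1 | intermediate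
16 | (2S,3S)-3-[(3S)-3-(tert-butyldimethylsilyloxy)-6-methylhepta-1,5-dien-2-yl]-2-hydroxycyclohexan-1-one | C=C([C@H](CC=C(C)C)O[Si](C)(C)C(C)(C)C)[C@@H]1CCCC(=O)[C@H]1O | intermediate
17 | (2S,3S)-3-[(3S)-3-(tert-butyldimethylsilyloxy)-6-methylhepta-1,5-dien-2-yl]-2-(triethylsilyloxy)cyclohexan-1-one | C=C([C@H](CC=C(C)C)O[Si](C)(C)C(C)(C)C)[C@@H]1CCCC(=O)[C@H]1O[Si](CC)(CC)CC | intermediate
18 | (5S,6S)-5-[(3S)-3-(tert-butyldimethylsilyloxy)-6-methylhepta-1,5-dien-2-yl]-6-(triethylsilyloxy)-1-(trimethylsilyloxy)cyclohex-1-ene (used crude) | C=C([C@H](CC=C(C)C)O[Si](C)(C)C(C)(C)C)[C@@H]1CCC=C(O[Si](C)(C)C)[C@H]1O[Si](CC)(CC)CC | intermediate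
19 | (5S,6S)-5-[(3S)-3-(tert-butyldimethylsilyloxy)-6-methylhepta-1,5-dien-2-yl]-6-(triethylsilyloxy)cyclohex-2-en-1-one | C=C([C@H](CC=C(C)C)O[Si](C)(C)C(C)(C)C)[C@@H]1CC=CC(=O)[C@H]1O[Si](CC)(CC)CC | intermediate
20 | (5S,6S)-5-[(3S)-3-(tert-butyldimethylsilyloxy)-6-methylhepta-1,5-dien-2-yl]-2-iodo-6-(triethylsilyloxy)cyclohex-2-en-1-one | C=C([C@H](CC=C(C)C)O[Si](C)(C)C(C)(C)C)[C@@H]1CC=C(I)C(=O)[C@H]1O[Si](CC)(CC)CC | intermediate
21 | (5S,6S)-5-[(3S)-3-(tert-butyldimethylsilyloxy)-6-methylhepta-1,5-dien-2-yl]-2-methyl-6-(triethylsilyloxy)cyclohex-2-en-1-one | C=C([C@H](CC=C(C)C)O[Si](C)(C)C(C)(C)C)[C@@H]1CC=C(C)C(=O)[C@H]1O[Si](CC)(CC)CC | intermediate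
22 | (1S,5S,6S)-5-[(3S)-3-(tert-butyldimethylsilyloxy)-6-methylhepta-1,5-dien-2-yl]-2-methyl-6-(triethylsilyloxy)cyclohex-2-en-1-ol | C=C([C@H](CC=C(C)C)O[Si](C)(C)C(C)(C)C)[C@@H]1CC=C(C)[C@H](O)[C@H]1O[Si](CC)(CC)CC | intermediate
23 | (1R,2R,3S,4S,6S)-4-[(3S)-3-(tert-butyldimethylsilyloxy)-6-methylhepta-1,5-dien-2-yl]-1-methyl-3-(triethylsilyloxy)-7-oxabicyclo[4.1.0]heptan-2-ol | C=C([C@H](CC=C(C)C)O[Si](C)(C)C(C)(C)C)[C@@H]1C[C@@H]2O[C@]2(C)[C@H](O)[C@H]1O[Si](CC)(CC)CC | intermediate
24 | (1S,3S,4S,6S)-4-[(3S)-3-(tert-butyldimethylsilyloxy)-6-methylhepta-1,5-dien-2-yl]-1-methyl-3-(triethylsilyloxy)-7-oxabicyclo[4.1.0]heptan-2-one | C=C([C@H](CC=C(C)C)O[Si](C)(C)C(C)(C)C)[C@@H]1C[C@@H]2O[C@]2(C)C(=O)[C@H]1O[Si](CC)(CC)CC | intermediate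
25 | (1S,3S,4S,6S)-4-[(3S)-3-(tert-butyldimethylsilyloxy)-6-methylhepta-1,5-dien-2-yl]-3-hydroxy-1-methyl-7-oxabicyclo[4.1.0]heptan-2-one | C=C([C@H](CC=C(C)C)O[Si](C)(C)C(C)(C)C)[C@@H]1C[C@@H]2O[C@]2(C)C(=O)[C@H]1O | intermediate
26 | (1S,3S,4S,6S)-4-[(3S)-3-(tert-butyldimethylsilyloxy)-6-methylhepta-1,5-dien-2-yl]-1-methyl-2-oxo-7-oxabicyclo[4.1.0]heptan-3-yl 3-methylbut-2-enoate | C=C([C@H](CC=C(C)C)O[Si](C)(C)C(C)(C)C)[C@@H]1C[C@@H]2O[C@]2(C)C(=O)[C@H]1OC(=O)C=C(C)C | intermediate
27 | (1S,3S,4S,6S)-4-[(3S)-3-hydroxy-6-methylhepta-1,5-dien-2-yl]-1-methyl-2-oxo-7-oxabicyclo[4.1.0]heptan-3-yl 3-methylbut-2-enoate | C=C([C@H](CC=C(C)C)O)[C@@H]1C[C@@H]2O[C@]2(C)C(=O)[C@H]1OC(=O)C=C(C)C | intermediate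
28 | (1S,3S,4S,6S)-1-methyl-4-[(3S)-6-methyl-3-{[(2Z)-2-methylbut-2-enoyl]oxy}hepta-1,5-dien-2-yl]-2-oxo-7-oxabicyclo[4.1.0]heptan-3-yl 3-methylbut-2-enoate | C=C([C@H](CC=C(C)C)OC(=O)/C(C)=C\C)[C@@H]1C[C@@H]2O[C@]2(C)C(=O)[C@H]1OC(=O)C=C(C)C | target

## Step count and least certain steps

Total step count: 18 (six before the key step, the key step, eleven after it). Longest linear sequence: 18 steps from 1 to 28; 3 and 11 are commercial and enter in steps 2 and 7.

Step 7 (key step). The most likely failure is sluggish oxygen transfer to the aluminium-bound enolate, so that protonation to the non-hydroxylated ketone or addition of the enolate to the sulfonimine by-product takes over. A second risk is erosion of facial control at C4 if the C8 centre is mismatched with the ligand. Fallback, setting out from 10 and 11: the same copper-catalysed addition is run, but 14 is trapped with Me3SiOTf and the enol silane F1 is isolated. MeLi (THF, 0 °C) then releases the regiodefined lithium enolate F2, which is hydroxylated at −78 °C with (camphorsulfonyl)oxaziridine, whose imine by-product does not add to enolates. This separates carbon–carbon from carbon–oxygen bond formation and comes back to the route at 16.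

Step 12. The likely failure is poor facial selectivity in the hydride addition: if the half-chair with the C3 silyloxy group and the C4 chain pseudoaxial is the reactive one, hydride enters anti to the C3 oxygen and the C2 epimer results, which would steer the epoxidation to the wrong face. Fallback, setting out from 21: the C2-epimeric alcohol F3 that the reduction then delivers is inverted by a Mitsunobu esterification (4-nitrobenzoic acid, PPh3, DIAD) to the 4-nitrobenzoate F4, and brief methanolysis (K2CO3, MeOH, 0 °C) returns to the route at 22.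

Step 18. The likely failures are Z to E isomerisation of the activated angeloyl unit and slow acylation of the hindered allylic C8 hydroxyl, which would force conditions that favour the isomerisation. Fallback, setting out from 27: the hydroxyl is esterified with 2-(diphenoxyphosphoryl)propanoic acid (DCC, DMAP cat.), which has no alkene to isomerise, giving the phosphonoester F5. An Ando-type Horner–Wadsworth–Emmons olefination with acetaldehyde (NaI, DBU, THF, −78 → 0 °C) then builds the Z alkene in place and arrives at 28.

Step 6. The likely failures are cleavage of the silyl ether by the Lewis-acidic boron bromide and HBr addition across C10=C11 during protonolysis. Fallback, setting out from 8: α-selective hydrostannation (Bu3SnH, Mo(CO)3(CNt-Bu)3 cat., THF, 55 °C) gives the 2-stannyl alkene F6 under neutral conditions, and bromodestannylation with NBS (CH2Cl2, −78 °C), which is much faster at the carbon–tin bond than at an alkene, returns to the route at 10.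

## Further compounds

F1 | step 7 | {[(3R)-3-[(3S)-3-(tert-butyldimethylsilyloxy)-6-methylhepta-1,5-dien-2-yl]cyclohex-1-en-1-yl]oxy}trimethylsilane | C=C([C@H](CC=C(C)C)O[Si](C)(C)C(C)(C)C)[C@@H]1CCCC(O[Si](C)(C)C)=C1
F2 | step 7 | lithium (3R)-3-[(3S)-3-(tert-butyldimethylsilyloxy)-6-methylhepta-1,5-dien-2-yl]cyclohex-1-en-1-olate | C=C([C@H](CC=C(C)C)O[Si](C)(C)C(C)(C)C)[C@@H]1CCCC(O[Li])=C1
F3 | step 12 | (1R,5S,6S)-5-[(3S)-3-(tert-butyldimethylsilyloxy)-6-methylhepta-1,5-dien-2-yl]-2-methyl-6-(triethylsilyloxy)cyclohex-2-en-1-ol | C=C([C@H](CC=C(C)C)O[Si](C)(C)C(C)(C)C)[C@@H]1CC=C(C)[C@@H](O)[C@H]1O[Si](CC)(CC)CC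
F4 | step 12 | (1S,5S,6S)-5-[(3S)-3-(tert-butyldimethylsilyloxy)-6-methylhepta-1,5-dien-2-yl]-2-methyl-6-(triethylsilyloxy)cyclohex-2-en-1-yl 4-nitrobenzoate | C=C([C@H](CC=C(C)C)O[Si](C)(C)C(C)(C)C)[C@@H]1CC=C(C)[C@H](OC(=O)c2ccc(cc2)[N+](=O)[O-])[C@H]1O[Si](CC)(CC)CC
F5 | step 18 | (1S,3S,4S,6S)-4-[(3S)-3-{[2-(diphenoxyphosphoryl)propanoyl]oxy}-6-methylhepta-1,5-dien-2-yl]-1-methyl-2-oxo-7-oxabicyclo[4.1.0]heptan-3-yl 3-methylbut-2-enoate (both epimers at the phosphonate carbon) | C=C([C@H](CC=C(C)C)OC(=O)C(C)P(=O)(Oc1ccccc1)Oc1ccccc1)[C@@H]1C[C@@H]2O[C@]2(C)C(=O)[C@H]1OC(=O)C=C(C)C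
F6 | step 6 | tributyl[(3S)-3-(tert-butyldimethylsilyloxy)-6-methylhepta-1,5-dien-2-yl]stannane | CCCC[Sn](CCCC)(CCCC)C(=C)[C@H](CC=C(C)C)O[Si](C)(C)C(C)(C)C
A1 | alternative 1 | (5R,6S)-6-(tert-butyldimethylsilyloxy)-5-[(2R,3S)-2-(hydroxymethyl)-3-(3-methylbut-2-en-1-yl)oxiran-2-yl]-2-methylcyclohex-2-en-1-one | OC[C@]1(O[C@H]1CC=C(C)C)[C@@H]2CC=C(C)C(=O)[C@H]2O[Si](C)(C)C(C)(C)C
A2 | alternative 1 | (5S,6S)-6-(tert-butyldimethylsilyloxy)-5-[(2Z)-1-hydroxy-6-methylhepta-2,5-dien-2-yl]-2-methylcyclohex-2-en-1-one | OC/C(=C\CC=C(C)C)[C@@H]1CC=C(C)C(=O)[C@H]1O[Si](C)(C)C(C)(C)C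
A3 | alternative 2 | (1R,2S,3S,6R)-3-[(3S)-3-(tert-butyldimethylsilyloxy)-6-methylhepta-1,5-dien-2-yl]-2-[(4-methoxyphenyl)methoxy]bicyclo[4.1.0]heptan-1-ol | C=C([C@H](CC=C(C)C)O[Si](C)(C)C(C)(C)C)[C@@H]1CC[C@@H]2C[C@]2(O)[C@H]1OCc3ccc(OC)cc3
A4 | alternative 2 | methyl (2S,3S)-3-[(3S)-3-(tert-butyldimethylsilyloxy)-6-methylhepta-1,5-dien-2-yl]-2-[(4-methoxyphenyl)methoxy]hept-6-enoate | C=C([C@H](CC=C(C)C)O[Si](C)(C)C(C)(C)C)[C@H](CCC=C)[C@H](OCc1ccc(OC)cc1)C(=O)OC
A5 | alternative 3 | (1S,5S,6S)-5-[(3S)-3-(tert-butyldimethylsilyloxy)-6-methylhepta-1,5-dien-2-yl]-2-methyl-6-(triethylsilyloxy)cyclohex-2-en-1-ol | C=C([C@H](CC=C(C)C)O[Si](C)(C)C(C)(C)C)[C@@H]1CC=C(C)[C@H](O)[C@H]1O[Si](CC)(CC)CC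
A6 | alternative 3 | triethyl{[(1S,2Z,4S)-4-(tert-butyldimethylsilyloxy)-1-[(2R,3S)-3-ethenyl-3-methyloxiran-2-yl]-7-methyl-3-[(trimethylsilyl)methyl]octa-2,6-dien-1-yl]oxy}silane | C[Si](C)(C)C/C(=C\[C@H](O[Si](CC)(CC)CC)[C@H]1O[C@@]1(C)C=C)[C@H](CC=C(C)C)O[Si](C)(C)C(C)(C)C
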